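## The problem

The target is a flavone: ring A is the benzo ring, ring C the pyranone, and ring B the 2-aryl group. Every chromone position except C8 is substituted: 5-OH, a 3-methyl-2-oxobutyl chain at C6, 7-OMe, a prenyl group at C3, and a 2,4-dihydroxyphenyl group at C2. There is no stereocentre, so nothing has to be controlled in that sense; the stereogenic carbons that appear on the way are transient and are erased by oxidation or aromatisation. The difficulty is regiochemical. Five different groups must be placed around ring A, the two oxygens flanking C6 must end up different (free at C5, methylated at C7), and ring C must close through the ring A oxygen and not through the 2′-oxygen of ring B. The prenyl olefin rules out hydrogenolysis and strong oxidants and is at risk from protic and Lewis acids (hydration, HCl addition, cyclisation). The chain ketone has acidic benzylic α-protons that would compete in any enolate chemistry, and once the 5-OH is free it can condense with that ketone to a benzofuran under acid. The enabling feature is C4: a lone carbonyl carbon bonded only to C4a of ring A and to C3, which carries the prenyl group and is the α-carbon of the aryl ketone formed by C2 and ring B. C4 can therefore be carbon monoxide inserted between a ring A halide at C4a and the enolate of a B-ring ketone whose tail already is the prenyl group. C4a lies ortho to O1 in a ring whose phenol precursor is symmetric, so the halogen can only enter at the right carbon.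

## Retrosynthesis

**Target 22 to 21.** The O–CH3 bond at C5 is cut last. Carrying both ring A oxygens as methyl ethers keeps ring A symmetric for as long as possible. The 5-methoxy group is the only one peri to the C4 carbonyl, so a chelation-controlled Lewis acid demethylation can tell it from the 7-methoxy group. The forward step must spare the prenyl group and the chain ketone.

**21 to 20.** The two B-ring phenols and the chain ketone are unmasked together. The cut removes two methoxymethyl ethers and one dioxolane, all acid-labile. Doing this while C5 is still methylated means the liberated chain ketone has no neighbouring phenol to cyclise onto. Flavone 20 is fully protected and non-polar.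

**20 to 17.** The O1–C2 bond of ring C is cut, with the C2=C3 unsaturation traced back to a dehydration. The neighbouring cut at O1–C8a would demand an aryl halide at C8a and a metal-mediated C–O coupling on a base-sensitive diketone. The O1–C2 cut needs only a phenol and a carbonyl group. The forward reaction frees the ring A oxygen alone (silyl ether, fluoride), giving phenol 18, which closes to hemiketal 19 and loses water. The B-ring oxygens must stay protected during this closure so that only one phenol can reach a carbonyl.

**17 to 8, 14 and 15.** Both bonds to C4 are cut: C4a–C4 and C4–C3. This gives aryl iodide 8, ketone 14 and carbon monoxide 15. The neighbouring cuts are a crossed Claisen acylation with a ring A ester and a Baker–Venkataraman shift from a ring A homoprenyl ketone. Both require a carboxyl or acyl group on the di-ortho-substituted ring A, which costs extra steps, and the first asks a ketone enolate to attack a very hindered ester. The carbonylative cut uses the aryl iodide directly, takes C4 from a gas, and brings C3 with its prenyl group already in place. The forward reaction needs CO insertion before coupling and C-acylation of the enolate; no ring closes.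

**8 to 7.** The C4a–I bond is cut. In 7 the only two free ring positions are mirror images, each ortho to the silyloxy group, so electrophilic iodination has a single possible outcome. The silyl ether that was put on for the lithiation is kept and later serves as the mask of O1.

**7 to 6 to 5.** The dioxolane goes back to ketone 6 and this to carbinol 5. The ketal is not optional: a free benzylic ketone in 8 would be deprotonated in the key step and become a second enolate.

**5 to 2 and 3.** The bond between C6 and the benzylic carbon of the chain is cut. Silyl ether 2, made from phenol 1, is lithiated between its two methoxy groups to aryllithium 4, which opens racemic epoxide 3 at its CH2 terminus. The alternative of arylating a preformed ketone would require a halide at the most hindered ring position. The lithiation must go between the methoxy groups and not next to the bulky silyloxy group.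

**14 to 13 to 10 and 11.** The ketone carbonyl is traced to carbinol 13 and this to aldehyde 10 and Grignard reagent 12, made from bromide 11. Aldehyde 10 is the bis-methoxymethyl ether of aldehyde 9. Three routine steps give a ketone whose α-carbon is the future C3 and whose tail is the complete prenyl group.

## Roads not taken

**Alternative 1:** Ring A is removed altogether. Irradiating the 6-diazoacetylpyranone A2 with the siloxyalkyne A3 would trigger a Wolff shift (C8–C8a), ketene–alkyne [2+2] addition (C5–C6, C7–C8), cyclobutenone opening and 6π closure (C4a–C5), giving the 5-hydroxy-7-silyloxyflavone A1.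
- Merits: the polarity of the ynol ether fixes the whole ring A pattern. The 5-OH is born free and the 7-oxygen silylated, so the two ring A oxygens are differentiated without a late Lewis acid next to the prenyl group. In this respect the road is better than the chosen plan, which must accept a BCl3 demethylation in step 12.
- Weak points: the γ-pyrone chromophore and the prenyl olefin are both present during irradiation, so pyrone photoisomerisation and ketene–olefin cycloaddition compete. The 6π closure must engage the double bond of an electron-poor vinylogous ester. A2 (a trisubstituted pyranone acid turned into a diazoketone) and A3 (an ynol silyl ether carrying a ketal) each need a synthesis at least as long as those of 8 and 14. After A1 the 7-oxygen still has to be desilylated and methylated.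
- Comparison: against the cleaner oxygen differentiation, the chosen plan sets two short fragment syntheses from cheap aromatics, a thermal key step, and no photochemistry on a prenylated chromophore.

**Alternative 2:** The cut is at C3–C4 and O1–C2, with ring B and the first prenyl carbon delivered as the 4-hydroxycoumarin A6 and ring A as the o-acetoxy aroyl chloride A5. O-acylation of A6, acyl migration to C3, acetate cleavage and addition–elimination of the phenoxide at the coumarin C4 would give the lactone-bridged flavone A4.
- Merits: classical acyl-transfer chemistry, no gas and no transition metal. The 2′-oxygen is locked in the lactone, so wrong-way closure of ring C is structurally impossible. On this point it is safer than step 10 of the chosen plan, which relies on protecting groups.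
- Weak points: in A4 the lactone carbonyl must still become the CH2 of a prenyl group. That means reducing it to the methylene level and attaching a 2-methylpropenyl unit next to the C4 carbonyl and a liberated 2′-phenol, which is several steps of uncertain chemoselectivity. The displacement at the coumarin C4 needs activation, because the 3-acyl-4-hydroxycoumarin is a strongly chelated tricarbonyl. A5 needs the same pentasubstituted ring A as 8 plus a carboxyl group.
- Comparison: the chosen plan brings the prenyl group complete as the tail of ketone 14 and needs three steps after the key step; this road has the more reliable key step but a long and doubtful tail.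

**Alternative 3:** The cut is at O1–C8a. The bromo diketone A8 (the analogue of 17 with bromine in place of the silyloxy group) would cyclise under copper catalysis (CuI, monovalent copper, with a phosphate base) through its B-side enol oxygen. The product is the flavone A7, identical in structure with 20.
- Merits: ring C closes under base in one operation, with no acid near the methoxymethyl ethers and no hemiketal dehydration. The A-side oxygen cannot compete, since it would form a four-membered ring. From A7 onward the two roads are the same. In ring closure this road is at least as good as step 10.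
- Weak points: A8 still has to be assembled, most directly by the same carbonylative coupling, so the alternative does not replace the key step but adds a demand to it. Ring A would need bromine at C8a and iodine at C4a. It would have to start from a bromoarene instead of phenol 1, where lithiation for the chain collides with bromine–lithium exchange, and palladium would have to choose C–I over C–Br. The copper step at about 100 °C with phosphate exposes a 2-alkyl-1,3-diketone to retro-Claisen cleavage.
- Comparison: the chosen plan takes O1 from the starting phenol, where as a silyl ether it also defines the iodination site by symmetry. The price is the acid-mediated dehydration of step 10.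

Key step: step 9

Assumption: the target is taken as the open-chain ketone drawn (no stereocentre), and racemic epoxide 3 is used because its carbinol centre is oxidised away in step 3.

## Route

Step 1
Reactants: 1 3,5-dimethoxyphenol
Product: 2 (3,5-dimethoxyphenoxy)triisopropylsilane
Conditions: TIPSCl, imidazole, DMF, 0 °C → rt
Reagents that add atoms: triisopropylsilyl chloride, CC(C)[Si](Cl)(C(C)C)C(C)C
Why: Standard silylation of a phenol; the bulky, weakly coordinating silyl ether keeps the oxygen from directing the lithiation and later serves as the fluoride-labile mask of O1.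

Step 2
Reactants: 2 (3,5-dimethoxyphenoxy)triisopropylsilane; 3 2-isopropyloxirane (racemic)
Product: 5 rac-1-[2,6-dimethoxy-4-(triisopropylsilyloxy)phenyl]-3-methylbutan-2-ol, via aryllithium 4 (not isolated)
Conditions: n-BuLi, THF, 0 °C → rt; then 3, BF3·OEt2, −78 °C; aq. NH4Cl
Reagents that add atoms: none
Why: Directed ortho-metalation: the two methoxy groups jointly direct n-BuLi to the carbon between them, while the silyloxy group is a poor director; BF3·OEt2-promoted opening of the terminal epoxide at its CH2 carbon then forms the aryl–CH2 bond. The new carbinol centre is racemic and is removed in step 3.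

Step 3
Reactants: 5 rac-1-[2,6-dimethoxy-4-(triisopropylsilyloxy)phenyl]-3-methylbutan-2-ol
Product: 6 1-[2,6-dimethoxy-4-(triisopropylsilyloxy)phenyl]-3-methylbutan-2-one
Conditions: Dess–Martin periodinane, NaHCO3, CH2Cl2, 0 °C → rt
Reagents that add atoms: none
Why: Dess–Martin oxidation of a secondary alcohol; the buffered, non-acidic conditions leave the aryl silyl ether and the electron-rich ring untouched.

Step 4
Reactants: 6 1-[2,6-dimethoxy-4-(triisopropylsilyloxy)phenyl]-3-methylbutan-2-one
Product: 7 {3,5-dimethoxy-4-[(2-isopropyl-1,3-dioxolan-2-yl)methyl]phenoxy}triisopropylsilane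
Conditions: (Me3SiOCH2)2, TMSOTf (cat.), CH2Cl2, −78 → −20 °C; pyridine quench
Reagents that add atoms: 1,2-bis(trimethylsilyloxy)ethane, C[Si](C)(C)OCCO[Si](C)(C)C
Why: Aprotic ketalisation with the bis-silylated glycol under silyl triflate catalysis converts hindered, enolisable ketones to dioxolanes at low temperature; the ketal removes the acidic benzylic α-protons that would otherwise compete as an enolate in step 9.

Step 5
Reactants: 7 {3,5-dimethoxy-4-[(2-isopropyl-1,3-dioxolan-2-yl)methyl]phenoxy}triisopropylsilane
Product: 8 {2-iodo-3,5-dimethoxy-4-[(2-isopropyl-1,3-dioxolan-2-yl)methyl]phenoxy}triisopropylsilane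
Conditions: NIS, MeCN, 0 °C → rt, dark
Reagents that add atoms: N-iodosuccinimide, O=C1CCC(=O)N1I
Why: Electrophilic aromatic iodination of a trioxygenated ring; the only two free positions are equivalent by symmetry (each ortho to the silyloxy group and para to a methoxy group), so mono-iodination can only give 8.

Step 6
Reactants: 9 2,4-dihydroxybenzaldehyde
Product: 10 2,4-bis(methoxymethoxy)benzaldehyde
Conditions: MOMCl, iPr2NEt, CH2Cl2, 0 °C → reflux
Reagents that add atoms: chloromethyl methyl ether, COCCl
Why: Methoxymethyl ether formation; excess reagent and warming also alkylate the hydrogen-bonded 2-hydroxyl.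

Step 7
Reactants: 10 2,4-bis(methoxymethoxy)benzaldehyde; 11 5-bromo-2-methylpent-2-ene
Product: 13 rac-1-[2,4-bis(methoxymethoxy)phenyl]-5-methylhex-4-en-1-ol, via homoprenylmagnesium bromide 12 (not isolated)
Conditions: Mg, THF, rt; then 10, 0 °C; aq. NH4Cl
Reagents that add atoms: none
Why: Grignard addition to an aryl aldehyde; the carbinol centre is formed racemic and is removed in step 8.

Step 8
Reactants: 13 rac-1-[2,4-bis(methoxymethoxy)phenyl]-5-methylhex-4-en-1-ol
Product: 14 1-[2,4-bis(methoxymethoxy)phenyl]-5-methylhex-4-en-1-one
Conditions: Dess–Martin periodinane, NaHCO3, CH2Cl2, rt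
Reagents that add atoms: none
Why: Dess–Martin oxidation of a benzylic alcohol; the trisubstituted olefin and the acetal ethers are inert.

Step 9
Reactants: 8 {2-iodo-3,5-dimethoxy-4-[(2-isopropyl-1,3-dioxolan-2-yl)methyl]phenoxy}triisopropylsilane; 14 1-[2,4-bis(methoxymethoxy)phenyl]-5-methylhex-4-en-1-one; 15 carbon monoxide
Product: 17 rac-1-[2,4-bis(methoxymethoxy)phenyl]-3-{2,4-dimethoxy-3-[(2-isopropyl-1,3-dioxolan-2-yl)methyl]-6-(triisopropylsilyloxy)phenyl}-2-(3-methylbut-2-en-1-yl)propane-1,3-dione, via sodium enolate 16 (not isolated)
Conditions: 14 (2 equiv.), NaN(SiMe3)2 (2 equiv.), THF, 0 °C; then 8, Pd(OAc)2 (5 mol%), Xantphos (6 mol%), CO (1 atm), dioxane, 80 °C; aq. NH4Cl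
Reagents that add atoms: none
Why: Pd(OAc)2 is reduced in situ to zerovalent palladium, which inserts into the C4a–I bond of 8; the aryl divalent palladium complex, flanked by methoxy and silyloxy groups, takes up CO to give an aroyl palladium species (C4a–C4), and displacement of iodide by enolate 16 followed by C–C reductive elimination forms C4–C3. The closest known reaction type is the palladium-catalysed carbonylative α-arylation of aryl alkyl ketones with aryl iodides to 1,3-diketones. No ring closes in this step. The one new stereocentre, the prenyl-bearing carbon between the carbonyls, is formed racemic and needs no control because it is enolisable and becomes sp2 in step 10. CO insertion must outrun direct α-arylation: the two ortho substituents and the wide bite angle of Xantphos slow aryl–enolate reductive elimination and favour migratory insertion under 1 atm of CO. C- over O-acylation is needed: reductive elimination at palladium proceeds through the soft carbon terminus, and the second equivalent of 16 converts the acidic product to its diketonate, which protects it from retro-Claisen attack and from a second acylation. The dioxolane in 8 leaves 14 as the only enolisable ketone, and the prenyl olefin, acetal ethers and silyl ether are inert to the base and to zerovalent palladium.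

Step 10
Reactants: 17 rac-1-[2,4-bis(methoxymethoxy)phenyl]-3-{2,4-dimethoxy-3-[(2-isopropyl-1,3-dioxolan-2-yl)methyl]-6-(triisopropylsilyloxy)phenyl}-2-(3-methylbut-2-en-1-yl)propane-1,3-dione
Product: 20 2-[2,4-bis(methoxymethoxy)phenyl]-5,7-dimethoxy-6-[(2-isopropyl-1,3-dioxolan-2-yl)methyl]-3-(3-methylbut-2-en-1-yl)-4H-chromen-4-one, via free phenol diketone 18 (not isolated), via cyclic hemiketal 19 (not isolated)
Conditions: Bu4NF, AcOH, THF, 0 °C; work-up; then CSA (cat.), 4 Å MS, CH2Cl2, rt
Reagents that add atoms: none
Why: Buffered fluoride cleaves the aryl silyl ether, and the freed phenol adds to the B-ring carbonyl (the only one it can reach in a six-membered ring) while the B-ring oxygens are still protected and cannot compete. Catalytic acid in dry CH2Cl2 ionises the hemiketal to a cation stabilised by O1 and the dialkoxyphenyl ring, and loss of H3 gives the chromone; this is the classical cyclodehydration of o-hydroxyaryl 1,3-diketones to flavones, run mildly enough to keep the acetal groups.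

Step 11
Reactants: 20 2-[2,4-bis(methoxymethoxy)phenyl]-5,7-dimethoxy-6-[(2-isopropyl-1,3-dioxolan-2-yl)methyl]-3-(3-methylbut-2-en-1-yl)-4H-chromen-4-one
Product: 21 2-(2,4-dihydroxyphenyl)-5,7-dimethoxy-6-(3-methyl-2-oxobutyl)-3-(3-methylbut-2-en-1-yl)-4H-chromen-4-one
Conditions: 2 M aq. HCl, MeOH/THF, 45 °C
Reagents that add atoms: water, O
Why: Acid hydrolysis of two methoxymethyl ethers and one dioxolane, as routinely used on prenylated flavonoids; C5 is still methylated, so the liberated chain ketone has no neighbouring phenol with which to form a benzofuran.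

Step 12
Reactants: 21 2-(2,4-dihydroxyphenyl)-5,7-dimethoxy-6-(3-methyl-2-oxobutyl)-3-(3-methylbut-2-en-1-yl)-4H-chromen-4-one
Product: 22 2-(2,4-dihydroxyphenyl)-5-hydroxy-7-methoxy-6-(3-methyl-2-oxobutyl)-3-(3-methylbut-2-en-1-yl)-4H-chromen-4-one
Conditions: BCl3, CH2Cl2, −78 → −20 °C; then H2O
Reagents that add atoms: none
Why: Chelation-controlled demethylation: BCl3 bridges the C4 carbonyl oxygen and the 5-methoxy oxygen in a six-membered chelate and chloride removes only that methyl group; the 7-methoxy group has no such chelate, and the low temperature limits acid damage to the prenyl group.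

## Compound list

1 | 3,5-dimethoxyphenol | COc1cc(O)cc(OC)c1 | starting material
2 | (3,5-dimethoxyphenoxy)triisopropylsilane | COc1cc(O[Si](C(C)C)(C(C)C)C(C)C)cc(OC)c1 | intermediate
3 | 2-isopropyloxirane (racemic) | CC(C)C1CO1 | starting material
4 | [2,6-dimethoxy-4-(triisopropylsilyloxy)phenyl]lithium | [Li]c1c(OC)cc(O[Si](C(C)C)(C(C)C)C(C)C)cc1OC | intermediate (not isolated)
5 | rac-1-[2,6-dimethoxy-4-(triisopropylsilyloxy)phenyl]-3-methylbutan-2-ol | COc1cc(O[Si](C(C)C)(C(C)C)C(C)C)cc(OC)c1CC(O)C(C)C | intermediate
6 | 1-[2,6-dimethoxy-4-(triisopropylsilyloxy)phenyl]-3-methylbutan-2-one | COc1cc(O[Si](C(C)C)(C(C)C)C(C)C)cc(OC)c1CC(=O)C(C)C | intermediate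
7 | {3,5-dimethoxy-4-[(2-isopropyl-1,3-dioxolan-2-yl)methyl]phenoxy}triisopropylsilane | COc1cc(O[Si](C(C)C)(C(C)C)C(C)C)cc(OC)c1CC1(C(C)C)OCCO1 | intermediate
8 | {2-iodo-3,5-dimethoxy-4-[(2-isopropyl-1,3-dioxolan-2-yl)methyl]phenoxy}triisopropylsilane | COc1cc(O[Si](C(C)C)(C(C)C)C(C)C)c(I)c(OC)c1CC1(C(C)C)OCCO1 | intermediate
9 | 2,4-dihydroxybenzaldehyde | O=Cc1ccc(O)cc1O | starting material
10 | 2,4-bis(methoxymethoxy)benzaldehyde | COCOc1ccc(C=O)c(OCOC)c1 | intermediate
11 | 5-bromo-2-methylpent-2-ene | CC(C)=CCCBr | starting material
12 | (4-methylpent-3-en-1-yl)magnesium bromide | CC(C)=CCC[Mg]Br | intermediate (not isolated)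
13 | rac-1-[2,4-bis(methoxymethoxy)phenyl]-5-methylhex-4-en-1-ol | CC(C)=CCCC(O)c1ccc(OCOC)cc1OCOC | intermediate
14 | 1-[2,4-bis(methoxymethoxy)phenyl]-5-methylhex-4-en-1-one | CC(C)=CCCC(=O)c1ccc(OCOC)cc1OCOC | intermediate
15 | carbon monoxide | [C-]#[O+] | starting material
16 | sodium (Z)-1-[2,4-bis(methoxymethoxy)phenyl]-5-methylhexa-1,4-dien-1-olate | CC(C)=CC/C=C(\[O-])c1ccc(OCOC)cc1OCOC.[Na+] | intermediate (not isolated)
17 | rac-1-[2,4-bis(methoxymethoxy)phenyl]-3-{2,4-dimethoxy-3-[(2-isopropyl-1,3-dioxolan-2-yl)methyl]-6-(triisopropylsilyloxy)phenyl}-2-(3-methylbut-2-en-1-yl)propane-1,3-dione (keto/enol mixture) | COc1cc(O[Si](C(C)C)(C(C)C)C(C)C)c(C(=O)C(CC=C(C)C)C(=O)c2ccc(OCOC)cc2OCOC)c(OC)c1CC1(C(C)C)OCCO1 | intermediate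
18 | rac-1-[2,4-bis(methoxymethoxy)phenyl]-3-{6-hydroxy-2,4-dimethoxy-3-[(2-isopropyl-1,3-dioxolan-2-yl)methyl]phenyl}-2-(3-methylbut-2-en-1-yl)propane-1,3-dione | COc1cc(O)c(C(=O)C(CC=C(C)C)C(=O)c2ccc(OCOC)cc2OCOC)c(OC)c1CC1(C(C)C)OCCO1 | intermediate (not isolated)
19 | 2-[2,4-bis(methoxymethoxy)phenyl]-2-hydroxy-5,7-dimethoxy-6-[(2-isopropyl-1,3-dioxolan-2-yl)methyl]-3-(3-methylbut-2-en-1-yl)chroman-4-one (racemic diastereomer mixture) | COc1cc2OC(O)(c3ccc(OCOC)cc3OCOC)C(CC=C(C)C)C(=O)c2c(OC)c1CC1(C(C)C)OCCO1 | intermediate (not isolated)
20 | 2-[2,4-bis(methoxymethoxy)phenyl]-5,7-dimethoxy-6-[(2-isopropyl-1,3-dioxolan-2-yl)methyl]-3-(3-methylbut-2-en-1-yl)-4H-chromen-4-one | COc1cc2oc(-c3ccc(OCOC)cc3OCOC)c(CC=C(C)C)c(=O)c2c(OC)c1CC1(C(C)C)OCCO1 | intermediate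
21 | 2-(2,4-dihydroxyphenyl)-5,7-dimethoxy-6-(3-methyl-2-oxobutyl)-3-(3-methylbut-2-en-1-yl)-4H-chromen-4-one | COc1cc2oc(-c3ccc(O)cc3O)c(CC=C(C)C)c(=O)c2c(OC)c1CC(=O)C(C)C | intermediate
22 | 2-(2,4-dihydroxyphenyl)-5-hydroxy-7-methoxy-6-(3-methyl-2-oxobutyl)-3-(3-methylbut-2-en-1-yl)-4H-chromen-4-one | COc1cc2oc(-c3ccc(O)cc3O)c(CC=C(C)C)c(=O)c2c(O)c1CC(=O)C(C)C | target

## Step count and least certain steps

Total: 12 steps. Longest linear sequence: 9 steps (steps 1–5, 9, 10, 11, 12); the B-ring branch (steps 6–8) joins at step 9.

**Step 9 (key step).** The most likely failures are O-acylation of the enolate, direct α-arylation without CO uptake, and slow oxidative addition at the doubly ortho-substituted C–I bond leading to proto-deiodination. Base-induced migration of the silyl group from the phenol oxygen to the diketonate oxygen is also possible but would be harmless for step 10. The fallback makes the same two bonds by polar chemistry and sets out from 8. Iodine–lithium exchange (n-BuLi, THF, −78 °C) and quenching with DMF should give 2,4-dimethoxy-3-[(2-isopropyl-1,3-dioxolan-2-yl)methyl]-6-(triisopropylsilyloxy)benzaldehyde F1. Aldol addition of the lithium enolate of 14 (LiN(SiMe3)2, THF, −78 °C) should give the β-hydroxy ketone F2 as a diastereomer mixture. Dess–Martin oxidation of the carbinol then rejoins the route at 17.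

**Step 2.** The hindered aryllithium may complex BF3 faster than it opens the epoxide, or the Lewis acid may rearrange the epoxide by hydride shift, so that conversion stays low. The fallback sets out from 2 through aryllithium 4. Alkylation with prenyl bromide (CuI catalysis if needed) should give the prenylarene [3,5-dimethoxy-4-(3-methylbut-2-en-1-yl)phenoxy]triisopropylsilane F3. Hydroboration with BH3·SMe2 places boron on the less substituted olefin carbon, and oxidation with NaBO3·4H2O returns the secondary alcohol 5.

**Step 5.** Iodination next to the bulky silyloxy group may be sluggish, and forcing it with acid activators risks loss of the ketal or the silyl group. The fallback sets out from 7. Desilylation with Bu4NF should give the symmetric phenol 3,5-dimethoxy-4-[(2-isopropyl-1,3-dioxolan-2-yl)methyl]phenol F4. This far more reactive ring is iodinated with NIS at low temperature to the iodophenol F5, and re-silylation (TIPSCl, imidazole) rejoins the route at 8.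

**Step 10.** Dehydration of the hemiketal may be incomplete under acid mild enough for the methoxymethyl ethers, and if these are lost before ring C has closed, the 2′-oxygen can close the ring the wrong way. The fallback changes the B-ring protection to benzyl ethers, which tolerate strong acid. It sets out from 9 and rejoins at 22.
- Benzylation (BnBr, K2CO3, DMF) should give 2,4-bis(benzyloxy)benzaldehyde F6.
- Addition of 12 gives the carbinol F7, and Dess–Martin oxidation the ketone F8.
- Carbonylative coupling with 8 and 15 under the conditions of step 9 gives the diketone F9.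
- Bu4NF followed by HCl in MeOH desilylates, cyclodehydrates and removes the ketal, giving the dibenzyl flavone ketone F10.
- BCl3 with pentamethylbenzene as cation scavenger (−78 → −20 °C) cleaves both benzyl ethers and the 5-methyl ether to give 22.

**Step 12.** HCl liberated when the free phenols react with BCl3 may add to the prenyl olefin or ionise it, with hydrochlorination or cyclisation onto the C4 carbonyl oxygen; poor solubility of the diphenol in CH2Cl2 would aggravate this by requiring excess reagent and higher temperature. The fallback sets out from 21. Acetylation (Ac2O, pyridine) should give the soluble diacetate F11, which carries no free hydroxyl. BCl3 at −78 °C then removes the 5-methyl group to give the 5-hydroxy diacetate F12. Methanolysis (K2CO3, MeOH, 0 °C) rejoins the route at 22.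

## Further compounds

F1 | step 9 | 2,4-dimethoxy-3-[(2-isopropyl-1,3-dioxolan-2-yl)methyl]-6-(triisopropylsilyloxy)benzaldehyde | COc1cc(O[Si](C(C)C)(C(C)C)C(C)C)c(C=O)c(OC)c1CC1(C(C)C)OCCO1
F2 | step 9 | 1-[2,4-bis(methoxymethoxy)phenyl]-3-{2,4-dimethoxy-3-[(2-isopropyl-1,3-dioxolan-2-yl)methyl]-6-(triisopropylsilyloxy)phenyl}-3-hydroxy-2-(3-methylbut-2-en-1-yl)propan-1-one (racemic diastereomer mixture) | COc1cc(O[Si](C(C)C)(C(C)C)C(C)C)c(C(O)C(CC=C(C)C)C(=O)c2ccc(OCOC)cc2OCOC)c(OC)c1CC1(C(C)C)OCCO1
F3 | step 2 | [3,5-dimethoxy-4-(3-methylbut-2-en-1-yl)phenoxy]triisopropylsilane | COc1cc(O[Si](C(C)C)(C(C)C)C(C)C)cc(OC)c1CC=C(C)C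
F4 | step 5 | 3,5-dimethoxy-4-[(2-isopropyl-1,3-dioxolan-2-yl)methyl]phenol | COc1cc(O)cc(OC)c1CC1(C(C)C)OCCO1
F5 | step 5 | 2-iodo-3,5-dimethoxy-4-[(2-isopropyl-1,3-dioxolan-2-yl)methyl]phenol | COc1cc(O)c(I)c(OC)c1CC1(C(C)C)OCCO1
F6 | step 10 | 2,4-bis(benzyloxy)benzaldehyde | O=Cc1ccc(OCc2ccccc2)cc1OCc1ccccc1
F7 | step 10 | rac-1-[2,4-bis(benzyloxy)phenyl]-5-methylhex-4-en-1-ol | CC(C)=CCCC(O)c1ccc(OCc2ccccc2)cc1OCc1ccccc1
F8 | step 10 | 1-[2,4-bis(benzyloxy)phenyl]-5-methylhex-4-en-1-one | CC(C)=CCCC(=O)c1ccc(OCc2ccccc2)cc1OCc1ccccc1
F9 | step 10 | rac-1-[2,4-bis(benzyloxy)phenyl]-3-{2,4-dimethoxy-3-[(2-isopropyl-1,3-dioxolan-2-yl)methyl]-6-(triisopropylsilyloxy)phenyl}-2-(3-methylbut-2-en-1-yl)propane-1,3-dione | COc1cc(O[Si](C(C)C)(C(C)C)C(C)C)c(C(=O)C(CC=C(C)C)C(=O)c2ccc(OCc3ccccc3)cc2OCc2ccccc2)c(OC)c1CC1(C(C)C)OCCO1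
F10 | step 10 | 2-[2,4-bis(benzyloxy)phenyl]-5,7-dimethoxy-6-(3-methyl-2-oxobutyl)-3-(3-methylbut-2-en-1-yl)-4H-chromen-4-one | COc1cc2oc(-c3ccc(OCc4ccccc4)cc3OCc3ccccc3)c(CC=C(C)C)c(=O)c2c(OC)c1CC(=O)C(C)C
F11 | step 12 | 4-[5,7-dimethoxy-6-(3-methyl-2-oxobutyl)-3-(3-methylbut-2-en-1-yl)-4-oxo-4H-chromen-2-yl]-1,3-phenylene diacetate | COc1cc2oc(-c3ccc(OC(C)=O)cc3OC(C)=O)c(CC=C(C)C)c(=O)c2c(OC)c1CC(=O)C(C)C
F12 | step 12 | 4-[5-hydroxy-7-methoxy-6-(3-methyl-2-oxobutyl)-3-(3-methylbut-2-en-1-yl)-4-oxo-4H-chromen-2-yl]-1,3-phenylene diacetate | COc1cc2oc(-c3ccc(OC(C)=O)cc3OC(C)=O)c(CC=C(C)C)c(=O)c2c(O)c1CC(=O)C(C)C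
A1 | alternative 1 | 2-[2,4-bis(methoxymethoxy)phenyl]-5-hydroxy-6-[(2-isopropyl-1,3-dioxolan-2-yl)methyl]-3-(3-methylbut-2-en-1-yl)-7-(triisopropylsilyloxy)-4H-chromen-4-one | CC(C)C1(Cc2c(O[Si](C(C)C)(C(C)C)C(C)C)cc3oc(-c4ccc(OCOC)cc4OCOC)c(CC=C(C)C)c(=O)c3c2O)OCCO1
A2 | alternative 1 | 2-[2,4-bis(methoxymethoxy)phenyl]-6-(diazoacetyl)-3-(3-methylbut-2-en-1-yl)-4H-pyran-4-one | [N-]=[N+]=CC(=O)c1cc(=O)c(CC=C(C)C)c(-c2ccc(OCOC)cc2OCOC)o1
A3 | alternative 1 | triisopropyl{[3-(2-isopropyl-1,3-dioxolan-2-yl)prop-1-yn-1-yl]oxy}silane | CC(C)C1(CC#CO[Si](C(C)C)(C(C)C)C(C)C)OCCO1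
A4 | alternative 2 | lactone-bridged flavone, 8,10-dimethoxy-9-[(2-isopropyl-1,3-dioxolan-2-yl)methyl]-3-(methoxymethoxy)chromeno[4,3-b]chromene-6,7-dione | COc1cc2OC3=C(C(=O)c2c(OC)c1CC1(C(C)C)OCCO1)C(=O)Oc1cc(OCOC)ccc13
A5 | alternative 2 | 2-acetoxy-4,6-dimethoxy-5-[(2-isopropyl-1,3-dioxolan-2-yl)methyl]benzoyl chloride | COc1cc(OC(C)=O)c(C(=O)Cl)c(OC)c1CC1(C(C)C)OCCO1
A6 | alternative 2 | 4-hydroxy-7-(methoxymethoxy)-2H-chromen-2-one | O=c1cc(O)c2ccc(OCOC)cc2o1
A7 | alternative 3 | 2-[2,4-bis(methoxymethoxy)phenyl]-5,7-dimethoxy-6-[(2-isopropyl-1,3-dioxolan-2-yl)methyl]-3-(3-methylbut-2-en-1-yl)-4H-chromen-4-one (same structure as 20) | COc1cc2oc(-c3ccc(OCOC)cc3OCOC)c(CC=C(C)C)c(=O)c2c(OC)c1CC1(C(C)C)OCCO1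
A8 | alternative 3 | rac-1-[2,4-bis(methoxymethoxy)phenyl]-3-{6-bromo-2,4-dimethoxy-3-[(2-isopropyl-1,3-dioxolan-2-yl)methyl]phenyl}-2-(3-methylbut-2-en-1-yl)propane-1,3-dione | COc1cc(Br)c(C(=O)C(CC=C(C)C)C(=O)c2ccc(OCOC)cc2OCOC)c(OC)c1CC1(C(C)C)OCCO1
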